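**Retrosynthetic overview**
1. Daucane numbering is used: C1 = quaternary ring-fusion carbon with CH3, C2/C3 = CH2, C4 = carbinol carbon with iPr, C5 = ring-fusion CH, C6 = ester carbon, C7 = CHOH, C8/C9 = epoxide carbons (C8 with CH3), C10 = CH2, C14 = carbon on C8; β = face of the C1 methyl group.
2. Endgame on the α-face: 28 ⇐ desilylation ⇐ axial hydride reduction of a C7 ketone ⇐ α-epoxidation of the C8=C9 enone ⇐ C7 allylic oxidation of a silyl-protected 6α-ester; 6α-OH and 5α-H (trans fusion) ⇐ α-face hydroboration of C5=C6; C8 methyl ⇐ ester.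
3. Key disconnection: the C1–C10 σ-bond, made by a catalytic asymmetric tandem cyclopropanation/cis-divinylcyclopropane Cope rearrangement (formal [4+3]) that joins vinylcyclopentene 7 and methyl 2-diazobut-3-enoate 12, closes the seven-membered ring and sets the C1 quaternary centre.
4. Enabling feature: in the seven-membered ring C1–C5–C6–C7–C8–C9–C10, the bonds C5–C6 (oxygen at C6, ring-fusion H at C5) and C8–C9 (epoxide) are latent alkenes flanking C7. This is a cyclohepta-1,4-diene whose remaining saturated bond C1–C10 is exactly the bond formed when a C6–C7–C8 divinylcyclopropane rearranges; the five-membered ring supplies C1=C5 as one vinyl arm.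
5. Ring order: five-membered ring first (ozonolysis/aldol ring contraction of (S)-terpinen-4-ol, which brings the C4 stereocentre), then the seven-membered ring (key step), then the epoxide.

Key step: step 8

Remark: (S)-terpinen-4-ol is assumed to be used in high enantiomeric purity (enriched if the commercial lot requires it); diazo compounds 9, 10 and 12 are handled cold and 12 is not stored.

**Step 1**
Reactants: 1 (S)-terpinen-4-ol
Product: 2 (S)-triethyl{[4-methyl-1-(propan-2-yl)cyclohex-3-en-1-yl]oxy}silane
Conditions: Et3SiOTf, 2,6-lutidine, CH2Cl2, −78 → 0 °C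
Reagents that add atoms: triethylsilyl trifluoromethanesulfonate, CC[Si](CC)(CC)OS(=O)(=O)C(F)(F)F
Why: Silylation of the hindered tertiary alcohol with the silyl triflate is reliable and leaves the stereocentre untouched; the ether is needed because rhodium carbenoids insert into O–H bonds, and it later shields the β-face.

**Step 2**
Reactants: 2 (S)-triethyl{[4-methyl-1-(propan-2-yl)cyclohex-3-en-1-yl]oxy}silane
Product: 4 (S)-6-oxo-3-(propan-2-yl)-3-(triethylsilyloxy)heptanal, via secondary ozonide 3 (not isolated)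
Conditions: O3, CH2Cl2, −78 °C; then PPh3, −78 °C → rt
Reagents that add atoms: ozone, [O-][O+]=O
Why: Ozonolysis with reductive work-up cleaves the only C=C bond to the 1,6-keto aldehyde without touching the carbinol stereocentre.

**Step 3**
Reactants: 4 (S)-6-oxo-3-(propan-2-yl)-3-(triethylsilyloxy)heptanal
Product: 6 (R)-2-methyl-5-(propan-2-yl)-5-(triethylsilyloxy)cyclopent-1-ene-1-carbaldehyde, via aldol adduct 5 (not isolated)
Conditions: piperidine (0.2 equiv), AcOH (0.2 equiv), PhMe, 60 °C, 4 Å MS
Reagents that add atoms: none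
Why: Amine/acid-catalysed intramolecular aldol condensation (aldehyde enamine onto the methyl ketone, five-membered ring closure, then dehydration) is the standard ring contraction of cyclohexene-derived keto aldehydes and should give the tetrasubstituted enal with C1=C5 in place.

**Step 4**
Reactants: 6 (R)-2-methyl-5-(propan-2-yl)-5-(triethylsilyloxy)cyclopent-1-ene-1-carbaldehyde
Product: 7 (R)-triethyl{[2-ethenyl-3-methyl-1-(propan-2-yl)cyclopent-2-en-1-yl]oxy}silane
Conditions: Ph3PCH3Br, KOtBu, THF, 0 °C → rt
Reagents that add atoms: methylenetriphenylphosphorane (from methyltriphenylphosphonium bromide and KOtBu), C=P(c1ccccc1)(c1ccccc1)c1ccccc1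
Why: Wittig methylenation of the non-enolisable aldehyde gives the vinylcyclopentene diene; no stereocentre is formed.

**Step 5**
Reactants: 8 methyl acetoacetate
Product: 9 methyl 2-diazo-3-oxobutanoate
Conditions: 4-acetamidobenzenesulfonyl azide, Et3N, MeCN, 0 °C → rt
Reagents that add atoms: 4-acetamidobenzenesulfonyl azide, CC(=O)Nc1ccc(cc1)S(=O)(=O)N=[N+]=[N-]
Why: Regitz diazo transfer to the 1,3-dicarbonyl methylene is a standard, high-yielding reaction.

**Step 6**
Reactants: 9 methyl 2-diazo-3-oxobutanoate
Product: 10 methyl 2-diazo-3-hydroxybutanoate (racemic)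
Conditions: NaBH4, MeOH, 0 °C
Reagents that add atoms: none
Why: NaBH4 reduces the ketone and spares the diazo ester; the new carbinol centre is removed in the next step.

**Step 7**
Reactants: 10 methyl 2-diazo-3-hydroxybutanoate
Product: 12 methyl 2-diazobut-3-enoate, via dichlorophosphate ester 11 (not isolated)
Conditions: POCl3, Et3N, CH2Cl2, 0 °C; used at once as a cold pentane solution
Reagents that add atoms: none
Why: Phosphorylation and base-induced β-elimination (dehydration) give the vinyldiazoacetate, which is used at once because it cyclises to a pyrazole on standing.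

**Step 8**
Reactants: 7 (R)-triethyl{[2-ethenyl-3-methyl-1-(propan-2-yl)cyclopent-2-en-1-yl]oxy}silane; 12 methyl 2-diazobut-3-enoate
Product: 14 methyl (1R,4R)-4-(triethylsilyloxy)dauca-5,8-dien-14-oate, via cis-divinylcyclopropane 13 (not isolated)
Conditions: Rh2(S-DOSP)4 (1 mol %), 12 (2 equiv) added slowly, pentane, −40 °C → rt; then PhMe, 90 °C
Reagents that add atoms: none
Why: Rh2(S-DOSP)4 (a chiral prolinate complex of divalent rhodium) decomposes 12 to a donor/acceptor rhodium vinylcarbenoid that adds in a concerted, asynchronous [2+1] fashion to the terminal vinyl group C6=C7 of 7, the only alkene it can reach because the ring alkene C1=C5 is tetrasubstituted, and places the cyclopentenyl group cis to the vinyl group and trans to the ester, as is general for such carbenoids, to give cis-divinylcyclopropane 13. In 13 the two vinyl arms (C5=C1 and C9=C10) can lie over the three-membered ring, so a [3,3]-sigmatropic cis-divinylcyclopropane (Cope) rearrangement through the boat transition state breaks C6–C8 and forms C1–C10; the seven-membered ring is thus closed by a three-to-seven ring expansion and the transient three-membered ring by carbene [2+1] addition. The closest known reaction type is the rhodium-catalysed tandem cyclopropanation/Cope rearrangement (formal [4+3] cycloaddition) of vinyldiazoacetates with 1,3-dienes, which tolerates a fully substituted diene terminus and so builds quaternary carbons. The only stereocentre created, quaternary C1, is fixed by the boat geometry from the configuration of cyclopropane carbon C6, which the chiral catalyst sets; the S-configured catalyst is chosen because the R-configured one gives the opposite (2R) cyclopropane series with monosubstituted alkenes, and the distant C4 centre is expected to be a spectator. The step needs site selectivity (secured by the substitution pattern of 7), cis-divinyl diastereoselectivity (inherent to donor/acceptor carbenoids) and catalyst-controlled face selectivity. Because the C1 methyl group must point inside the boat, the rearrangement is expected to need gentle heating, hence the second stage in toluene.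

**Step 9**
Reactants: 14 methyl (1R,4R)-4-(triethylsilyloxy)dauca-5,8-dien-14-oate
Product: 16 methyl 6α-hydroxy-4β-(triethylsilyloxy)-5αH-dauc-8-en-14-oate, via C6 alkylborane 15 (not isolated)
Conditions: BH3·SMe2 (1.2 equiv), THF, 0 °C → rt; then 30% H2O2, pH 7 phosphate buffer, MeOH, 0 °C → rt
Reagents that add atoms: hydrogen peroxide, OO
Why: In this hydroboration/oxidation the electrophilic borane should select the electron-rich C5=C6 alkene over the enoate, boron goes to the less hindered C6, and syn addition from the α-face, opposite the pseudoaxial C1 methyl and C4 silyloxy groups (as with Δ5-steroids), sets 5α-H and, after oxidation with retention, 6α-OH, i.e. the trans ring fusion.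

**Step 10**
Reactants: 16 methyl 6α-hydroxy-4β-(triethylsilyloxy)-5αH-dauc-8-en-14-oate
Product: 17 4β-(triethylsilyloxy)-5αH-dauc-8-ene-6α,14-diol
Conditions: iBu2AlH (3.5 equiv), CH2Cl2, −78 °C; aq potassium sodium tartrate
Reagents that add atoms: none
Why: 1,2-Reduction of the conjugated methyl ester by iBu2AlH gives the primary allylic alcohol without touching the trisubstituted alkene or the silyl ether.

**Step 11**
Reactants: 17 4β-(triethylsilyloxy)-5αH-dauc-8-ene-6α,14-diol
Product: 19 4β-(triethylsilyloxy)-5αH-dauc-8-en-6α-ol (4-O-triethylsilyl jaeschkeanadiol), via allylic mesylate 18 (not isolated)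
Conditions: MsCl (1.05 equiv), Et3N, THF, −40 °C; then LiBHEt3 (4 equiv), −40 → 0 °C
Reagents that add atoms: none
Why: The primary allylic hydroxyl is sulfonylated selectively over the hindered secondary C6 hydroxyl, and SN2 hydride displacement of the mesylate turns C14 into the C8 methyl group with the C8=C9 alkene unmoved.

**Step 12**
Reactants: 20 4-hydroxybenzoic acid
Product: 22 4-(tert-butyldimethylsilyloxy)benzoic acid, via silyl ester 21 (not isolated)
Conditions: tBuMe2SiCl (2.3 equiv), imidazole, DMF, rt; then AcOH/THF/H2O, rt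
Reagents that add atoms: tert-butyldimethylsilyl chloride, CC(C)(C)[Si](C)(C)Cl
Why: Exhaustive silylation followed by selective hydrolysis of the labile silyl ester gives the phenol-protected acid.

**Step 13**
Reactants: 19 4β-(triethylsilyloxy)-5αH-dauc-8-en-6α-ol; 22 4-(tert-butyldimethylsilyloxy)benzoic acid
Product: 23 4β-(triethylsilyloxy)-5αH-dauc-8-en-6α-yl 4-(tert-butyldimethylsilyloxy)benzoate
Conditions: DCC, DMAP, CH2Cl2, rt
Reagents that add atoms: none
Why: Steglich esterification acylates the only free hydroxyl (secondary C6–OH) with retention of configuration, since the tertiary C4 oxygen is silylated.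

**Step 14**
Reactants: 23 4β-(triethylsilyloxy)-5αH-dauc-8-en-6α-yl 4-(tert-butyldimethylsilyloxy)benzoate
Product: 24 (7RS)-7-hydroxy-4β-(triethylsilyloxy)-5αH-dauc-8-en-6α-yl 4-(tert-butyldimethylsilyloxy)benzoate
Conditions: SeO2 (0.5 equiv), tBuOOH (3 equiv), CH2Cl2, rt → 40 °C
Reagents that add atoms: selenium dioxide (oxygen donor, regenerated), O=[Se]=O; tert-butyl hydroperoxide (terminal oxidant), CC(C)(C)OO
Why: Selenium dioxide allylic hydroxylation (ene reaction, then [2,3]-sigmatropic shift) should go to the ring CH2 attached to the more substituted alkene carbon, here C7, in preference to the C8 methyl and to C10 on the less substituted, neopentyl side, as in the C4 hydroxylation of Δ5-3-acyloxy steroids; the C7 configuration does not matter because it is erased in step 15.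

**Step 15**
Reactants: 24 (7RS)-7-hydroxy-4β-(triethylsilyloxy)-5αH-dauc-8-en-6α-yl 4-(tert-butyldimethylsilyloxy)benzoate
Product: 25 7-oxo-4β-(triethylsilyloxy)-5αH-dauc-8-en-6α-yl 4-(tert-butyldimethylsilyloxy)benzoate
Conditions: Dess–Martin periodinane, NaHCO3, CH2Cl2, 0 °C → rt
Reagents that add atoms: none
Why: Dess–Martin oxidation of the allylic alcohol gives the C7 enone under neutral conditions that preserve the ester and both silyl ethers.

**Step 16**
Reactants: 25 7-oxo-4β-(triethylsilyloxy)-5αH-dauc-8-en-6α-yl 4-(tert-butyldimethylsilyloxy)benzoate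
Product: 26 8α,9α-epoxy-7-oxo-4β-(triethylsilyloxy)-5αH-daucan-6α-yl 4-(tert-butyldimethylsilyloxy)benzoate
Conditions: dimethyldioxirane, acetone, 0 °C → rt
Reagents that add atoms: dimethyldioxirane, CC1(C)OO1
Why: Dimethyldioxirane epoxidises the enone alkene without base (which could enolise the α-acyloxy ketone or cleave the aryl silyl ether) and should approach the α-face, opposite the axial C1 methyl group, as in the α-epoxidation of Δ2-steroids, to set C8 and C9.

**Step 17**
Reactants: 26 8α,9α-epoxy-7-oxo-4β-(triethylsilyloxy)-5αH-daucan-6α-yl 4-(tert-butyldimethylsilyloxy)benzoate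
Product: 27 8α,9α-epoxy-7β-hydroxy-4β-(triethylsilyloxy)-5αH-daucan-6α-yl 4-(tert-butyldimethylsilyloxy)benzoate
Conditions: NaBH4, CeCl3·7H2O, MeOH, −78 °C
Reagents that add atoms: none
Why: Luche reduction should add hydride 1,2 along the axial trajectory on the α-face to give the equatorial 7β-alcohol, anti to the epoxide oxygen (the usual outcome of NaBH4/CeCl3 with α,β-epoxy ketones) and trans to the 6α-ester; the low temperature prevents acyl migration.

**Step 18**
Reactants: 27 8α,9α-epoxy-7β-hydroxy-4β-(triethylsilyloxy)-5αH-daucan-6α-yl 4-(tert-butyldimethylsilyloxy)benzoate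
Product: 28 (1R,4R,5S,6R,7S,8R,9S)-8,9-epoxy-4,7-dihydroxydaucan-6-yl 4-hydroxybenzoate (CNP0290052.1)
Conditions: nBu4NF, AcOH (1:1), THF, 0 °C → rt
Reagents that add atoms: none
Why: Fluoride cleaves the aryl silyl ether and the tertiary triethylsilyl ether, and buffering with AcOH suppresses 6→7 acyl migration and epoxide opening.

**Compound list**
1 | (S)-terpinen-4-ol, (1S)-4-methyl-1-(propan-2-yl)cyclohex-3-en-1-ol | CC(C)[C@]1(O)CCC(C)=CC1 | starting material
2 | (S)-triethyl{[4-methyl-1-(propan-2-yl)cyclohex-3-en-1-yl]oxy}silane | CC(C)[C@]1(O[Si](CC)(CC)CC)CCC(C)=CC1 | intermediate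
3 | secondary ozonide (1,2,4-trioxolane) of 2, mixture of diastereomers at the two acetal carbons | CC(C)[C@]1(O[Si](CC)(CC)CC)CCC2(C)OOC(C1)O2 | intermediate
4 | (S)-6-oxo-3-(propan-2-yl)-3-(triethylsilyloxy)heptanal | CC(C)[C@](O[Si](CC)(CC)CC)(CCC(C)=O)CC=O | intermediate
5 | (5R)-2-hydroxy-2-methyl-5-(propan-2-yl)-5-(triethylsilyloxy)cyclopentane-1-carbaldehyde, mixture at C1 and C2 | CC(C)[C@]1(O[Si](CC)(CC)CC)CCC(C)(O)C1C=O | intermediate
6 | (R)-2-methyl-5-(propan-2-yl)-5-(triethylsilyloxy)cyclopent-1-ene-1-carbaldehyde | CC(C)[C@]1(O[Si](CC)(CC)CC)CCC(C)=C1C=O | intermediate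
7 | (R)-triethyl{[2-ethenyl-3-methyl-1-(propan-2-yl)cyclopent-2-en-1-yl]oxy}silane | CC(C)[C@]1(O[Si](CC)(CC)CC)CCC(C)=C1C=C | intermediate
8 | methyl acetoacetate | COC(=O)CC(C)=O | starting material
9 | methyl 2-diazo-3-oxobutanoate | COC(=O)C(=[N+]=[N-])C(C)=O | intermediate
10 | methyl 2-diazo-3-hydroxybutanoate (racemic) | COC(=O)C(=[N+]=[N-])C(C)O | intermediate
11 | methyl 2-diazo-3-(dichlorophosphoryloxy)butanoate | COC(=O)C(=[N+]=[N-])C(C)OP(=O)(Cl)Cl | intermediate
12 | methyl 2-diazobut-3-enoate | COC(=O)C(=[N+]=[N-])C=C | intermediate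
13 | methyl (1S,2S)-1-ethenyl-2-[(5R)-2-methyl-5-(propan-2-yl)-5-(triethylsilyloxy)cyclopent-1-en-1-yl]cyclopropane-1-carboxylate (vinyl and cyclopentenyl cis) | COC(=O)[C@]1(C=C)C[C@H]1C1=C(C)CC[C@@]1(O[Si](CC)(CC)CC)C(C)C | intermediate
14 | methyl (1R,4R)-4-(triethylsilyloxy)dauca-5,8-dien-14-oate | CC(C)[C@]1(O[Si](CC)(CC)CC)CC[C@]2(C)CC=C(C(=O)OC)CC=C12 | intermediate
15 | methyl 6α-boranyl-4β-(triethylsilyloxy)-5αH-dauc-8-en-14-oate | CC(C)[C@]1(O[Si](CC)(CC)CC)CC[C@]2(C)CC=C(C(=O)OC)C[C@H](B)[C@H]21 | intermediate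
16 | methyl 6α-hydroxy-4β-(triethylsilyloxy)-5αH-dauc-8-en-14-oate | CC(C)[C@]1(O[Si](CC)(CC)CC)CC[C@]2(C)CC=C(C(=O)OC)C[C@H](O)[C@H]21 | intermediate
17 | 4β-(triethylsilyloxy)-5αH-dauc-8-ene-6α,14-diol | CC(C)[C@]1(O[Si](CC)(CC)CC)CC[C@]2(C)CC=C(CO)C[C@H](O)[C@H]21 | intermediate
18 | 6α-hydroxy-4β-(triethylsilyloxy)-5αH-dauc-8-en-14-yl methanesulfonate | CC(C)[C@]1(O[Si](CC)(CC)CC)CC[C@]2(C)CC=C(COS(C)(=O)=O)C[C@H](O)[C@H]21 | intermediate
19 | 4β-(triethylsilyloxy)-5αH-dauc-8-en-6α-ol (4-O-triethylsilyl jaeschkeanadiol) | CC(C)[C@]1(O[Si](CC)(CC)CC)CC[C@]2(C)CC=C(C)C[C@H](O)[C@H]21 | intermediate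
20 | 4-hydroxybenzoic acid | OC(=O)c1ccc(O)cc1 | starting material
21 | tert-butyldimethylsilyl 4-(tert-butyldimethylsilyloxy)benzoate | CC(C)(C)[Si](C)(C)OC(=O)c1ccc(O[Si](C)(C)C(C)(C)C)cc1 | intermediate
22 | 4-(tert-butyldimethylsilyloxy)benzoic acid | CC(C)(C)[Si](C)(C)Oc1ccc(cc1)C(O)=O | intermediate
23 | 4β-(triethylsilyloxy)-5αH-dauc-8-en-6α-yl 4-(tert-butyldimethylsilyloxy)benzoate | CC(C)[C@]1(O[Si](CC)(CC)CC)CC[C@]2(C)CC=C(C)C[C@H](OC(=O)c3ccc(O[Si](C)(C)C(C)(C)C)cc3)[C@H]21 | intermediate
24 | (7RS)-7-hydroxy-4β-(triethylsilyloxy)-5αH-dauc-8-en-6α-yl 4-(tert-butyldimethylsilyloxy)benzoate | CC(C)[C@]1(O[Si](CC)(CC)CC)CC[C@]2(C)CC=C(C)C(O)[C@H](OC(=O)c3ccc(O[Si](C)(C)C(C)(C)C)cc3)[C@H]21 | intermediate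
25 | 7-oxo-4β-(triethylsilyloxy)-5αH-dauc-8-en-6α-yl 4-(tert-butyldimethylsilyloxy)benzoate | CC(C)[C@]1(O[Si](CC)(CC)CC)CC[C@]2(C)CC=C(C)C(=O)[C@H](OC(=O)c3ccc(O[Si](C)(C)C(C)(C)C)cc3)[C@H]21 | intermediate
26 | 8α,9α-epoxy-7-oxo-4β-(triethylsilyloxy)-5αH-daucan-6α-yl 4-(tert-butyldimethylsilyloxy)benzoate | CC(C)[C@]1(O[Si](CC)(CC)CC)CC[C@]2(C)C[C@@H]3O[C@]3(C)C(=O)[C@H](OC(=O)c3ccc(O[Si](C)(C)C(C)(C)C)cc3)[C@H]21 | intermediate
27 | 8α,9α-epoxy-7β-hydroxy-4β-(triethylsilyloxy)-5αH-daucan-6α-yl 4-(tert-butyldimethylsilyloxy)benzoate | CC(C)[C@]1(O[Si](CC)(CC)CC)CC[C@]2(C)C[C@@H]3O[C@]3(C)[C@@H](O)[C@H](OC(=O)c3ccc(O[Si](C)(C)C(C)(C)C)cc3)[C@H]21 | intermediate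
28 | (1R,4R,5S,6R,7S,8R,9S)-8,9-epoxy-4,7-dihydroxydaucan-6-yl 4-hydroxybenzoate (1β-CH3, 4β-OH, 5α-H, 6α-ester, 7β-OH, 8α,9α-epoxide) | CC(C)[C@]1(O)CC[C@]2(C)C[C@@H]3O[C@]3(C)[C@@H](O)[C@H](OC(=O)c3ccc(O)cc3)[C@H]21 | target

**Step count and risks**
Total step count: 18. Longest linear sequence: 14 steps (steps 1–4, 8–11, 13–18, from (S)-terpinen-4-ol).

The three steps most likely to fail:

Step 8. The ring-expanding sigmatropic shift may stall because the C1 methyl group must sit inside the boat, so the cyclopropane could accumulate and epimerise on heating. The carbenoid may also be lost to dimerisation or pyrazole formation, and catalyst and substrate facial preferences may be mismatched. The fallback sets out from 6 and uses known reactions only. Allylmagnesium bromide (THF, −78 °C) adds 1,2 to the aldehyde to give the homoallylic alcohol F1. An anionic oxy-Cope rearrangement (KH, 18-crown-6, THF, 0 °C → rt) then transfers the allyl group to C1, making C1–C10 by a [3,3] shift, and releases the C1-allylated aldehyde F2 after protonation. C5 is equilibrated under the basic conditions, and C1 epimers would be separated. Zinc-mediated Barbier allylation with methyl 2-(bromomethyl)acrylate (Zn, aq NH4Cl, THF) gives the hydroxy diene ester F3, C6 epimers again being separated. Ring-closing metathesis (second-generation Grubbs catalyst, CH2Cl2, 40 °C) forms C8=C9 and comes back to the route at 16. This fallback has weaker stereocontrol than the main route.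

Step 9. The borane may not discriminate sufficiently between the hindered C5=C6 alkene and the enoate, or may add partly from the β-face. The fallback sets out from 14. The electrophilic peracid mCPBA (NaHCO3, CH2Cl2, 0 °C) selects the electron-rich alkene and gives the 5α,6α-epoxide F4. Reductive opening with Cp2TiCl (trivalent titanium, from Cp2TiCl2 and Mn, with 2,4,6-collidine hydrochloride and 1,4-cyclohexadiene in THF) cleaves the tertiary C5–O bond. The C5 radical takes hydrogen on the open α-face while the C6–O bond keeps its configuration, and the route is rejoined at 16.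

Step 14. Oxidation may go to the C8 methyl group instead of C7, or the ene reaction may be sluggish next to the acyloxy-bearing carbon. The fallback sets out from 19 and moves the oxidation to enolate chemistry. Dess–Martin oxidation gives the C6 ketone F5. Deprotonation at the allylic C7 (KN(SiMe3)2, THF, −78 °C) and oxidation with 2-(phenylsulfonyl)-3-phenyloxaziridine give the α-hydroxy ketone F6. Base-mediated α-ketol (enediol) isomerisation (DBU, CH2Cl2), driven by conjugation with C8=C9, gives the hydroxy enone F7 with the equatorial 6α-hydroxyl. Esterification with 22 (DCC, DMAP) comes back to the route at 25.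

**Further compounds**
F1 | step 8 | 1-[(5R)-2-methyl-5-(propan-2-yl)-5-(triethylsilyloxy)cyclopent-1-en-1-yl]but-3-en-1-ol (carbinol epimers) | CC(C)[C@]1(O[Si](CC)(CC)CC)CCC(C)=C1C(O)CC=C
F2 | step 8 | 2-methyl-5-(propan-2-yl)-2-(prop-2-en-1-yl)-5-(triethylsilyloxy)cyclopentane-1-carbaldehyde (1β-CH3, 5α-H, 4β-silyloxy in daucane numbering) | CC(C)[C@]1(O[Si](CC)(CC)CC)CC[C@](C)(CC=C)[C@H]1C=O
F3 | step 8 | methyl 4-hydroxy-2-methylidene-4-[2-methyl-5-(propan-2-yl)-2-(prop-2-en-1-yl)-5-(triethylsilyloxy)cyclopentyl]butanoate (6α-OH in daucane numbering) | CC(C)[C@]1(O[Si](CC)(CC)CC)CC[C@](C)(CC=C)[C@H]1[C@@H](O)CC(=C)C(=O)OC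
F4 | step 9 | methyl 5α,6α-epoxy-4β-(triethylsilyloxy)dauc-8-en-14-oate | CC(C)[C@]1(O[Si](CC)(CC)CC)CC[C@]2(C)CC=C(C(=O)OC)C[C@@H]3O[C@@]321
F5 | step 14 | 4β-(triethylsilyloxy)-5αH-dauc-8-en-6-one | CC(C)[C@]1(O[Si](CC)(CC)CC)CC[C@]2(C)CC=C(C)CC(=O)[C@H]21
F6 | step 14 | (7RS)-7-hydroxy-4β-(triethylsilyloxy)-5αH-dauc-8-en-6-one | CC(C)[C@]1(O[Si](CC)(CC)CC)CC[C@]2(C)CC=C(C)C(O)C(=O)[C@H]21
F7 | step 14 | 6α-hydroxy-4β-(triethylsilyloxy)-5αH-dauc-8-en-7-one | CC(C)[C@]1(O[Si](CC)(CC)CC)CC[C@]2(C)CC=C(C)C(=O)[C@H](O)[C@H]21
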